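**Retrosynthetic overview**
1. Ring A is bought in acetophenone 1. The γ-pyranone ring C is closed first with one added carbon (1 → enaminone 2 → chromone 3). Ring B is bought in aryl iodide 4.
2. Key disconnection: the C2–C1' bond between ring C and ring B, not a bond of the pyranone ring.
3. Polarity: chromone C2, normally the electrophilic Michael terminus, is made nucleophilic as the C2-zinc species 5, a β-acylvinyl anion (homoenolate-type d3 synthon). Pd catalysis joins it to the electrophilic ipso carbon of 4 to give target 6.
4. Ring order: A (bought) → C (step 1) → B attached (step 2).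

Assumption: the target is an achiral flavone with no stereocentre, so "single enantiomer" needs no stereocontrol.

**Step 1**
Reactants: 1 1-(2-hydroxy-4,5-dimethoxyphenyl)ethan-1-one
Product: 3 6,7-dimethoxy-4H-chromen-4-one, via enaminone 2 (not isolated)
Conditions: DMF-DMA (2.5 equiv), toluene, 110 °C, 3 h; evaporate; conc. HCl, CH2Cl2, 40 °C, 2 h
Reagents that add atoms: N,N-dimethylformamide dimethyl acetal (DMF-DMA), COC(OC)N(C)C
Why: Aminomethylenation of the methyl ketone gives the vinylogous amide 2, and acid-promoted intramolecular oxa-Michael addition of the phenol with elimination of dimethylamine (enaminone–chromone cyclisation) closes the pyranone; the aryl methyl ethers survive and no stereocentre is formed.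

**Step 2**
Reactants: 3 6,7-dimethoxy-4H-chromen-4-one; 4 5-iodo-1,2,3-trimethoxybenzene
Product: 6 Prosogerin C (6,7-dimethoxy-2-(3,4,5-trimethoxyphenyl)-4H-chromen-4-one), via chromon-2-ylzinc chloride 5 (not isolated)
Conditions: TMPZnCl·LiCl (1.2 equiv), THF, 25 °C, 1 h, no Lewis acid additive; then 4 (0.9 equiv), Pd(dba)2 (3 mol %), P(2-furyl)3 (6 mol %), 50 °C, 4 h
Reagents that add atoms: none
Why: Regioselective C–H zincation with the non-nucleophilic TMP-zinc amide should remove the most acidic proton, C2–H (sp2, next to the ring oxygen), without attacking the C4 carbonyl; the resulting β-acylvinyl anion equivalent 5 then undergoes Negishi cross-coupling with the electrophilic aryl carbon of 4, and no stereocentre is formed.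

**Compound list**
1 | 1-(2-hydroxy-4,5-dimethoxyphenyl)ethan-1-one | CC(=O)c1cc(OC)c(OC)cc1O | starting material
2 | (E)-3-(dimethylamino)-1-(2-hydroxy-4,5-dimethoxyphenyl)prop-2-en-1-one | CN(C)/C=C/C(=O)c1cc(OC)c(OC)cc1O | intermediate
3 | 6,7-dimethoxy-4H-chromen-4-one | COc1cc2occc(=O)c2cc1OC | intermediate
4 | 5-iodo-1,2,3-trimethoxybenzene | COc1cc(I)cc(OC)c1OC | starting material
5 | chloro(6,7-dimethoxy-4-oxo-4H-chromen-2-yl)zinc (as its LiCl complex) | COc1cc2oc([Zn]Cl)cc(=O)c2cc1OC | intermediate
6 | Prosogerin C, 6,7-dimethoxy-2-(3,4,5-trimethoxyphenyl)-4H-chromen-4-one | COc1cc2oc(-c3cc(OC)c(OC)c(OC)c3)cc(=O)c2cc1OC | target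

**Totals**
Total step count: 2. Longest linear sequence: 2 (1 → 3 → 6; 4 enters in step 2).

**Steps most likely to fail**
The route has only two steps, so the three weakest points are the two events of step 2 and then step 1.

First, step 2, the zincation event. The amide base may metalate C3 (carbonyl-directed) or an arene position next to a methoxy group, or open the pyranone, instead of giving 5. The C2 selectivity of TMPZnCl·LiCl without a Lewis acid is my recollection of how chromones behave and should be confirmed by a D2O or I2 quench before the coupling. The fallback sets out from 3 and reverses the polarity of the same bond. Pd(II)-catalysed conjugate addition of (3,4,5-trimethoxyphenyl)boronic acid to 3 (Pd(OCOCF3)2, 2,2'-bipyridine, DCE/H2O, 60 °C) gives racemic 6,7-dimethoxy-2-(3,4,5-trimethoxyphenyl)chroman-4-one F1. Dehydrogenation of F1 with catalytic I2 in DMSO at 120 °C gives the flavone, so this fallback comes back to the route at 6.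

Second, step 2, the cross-coupling event. Zinc species 5 may form but couple slowly with the electron-rich iodide 4, giving protodezincation back to 3 or homocoupling. The fallback sets out from 5 (made from 3 as in step 2) and turns the chromone into the electrophilic partner. Quenching 5 with I2 (THF, 0 °C) gives 2-iodo-6,7-dimethoxy-4H-chromen-4-one F2. Suzuki–Miyaura coupling of F2 with (3,4,5-trimethoxyphenyl)boronic acid (Pd(PPh3)4, K3PO4, dioxane with a little water, 80 °C) comes back to the route at 6.

Third, step 1. Enaminone 2 may cyclise incompletely or give tarry material on acid treatment. The fallback sets out from 1 and uses a formyl Claisen condensation instead. Treatment of 1 with ethyl formate (NaH, THF, 0 °C to rt) gives the cyclic hemiacetal 2-hydroxy-6,7-dimethoxychroman-4-one F3 (racemic). Dehydration of F3 with conc. HCl in AcOH at 60 °C comes back to the route at 3.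

**Further compounds**
F1 | step 2 | 6,7-dimethoxy-2-(3,4,5-trimethoxyphenyl)chroman-4-one (racemic) | COc1cc2c(cc1OC)C(=O)CC(O2)c1cc(OC)c(OC)c(OC)c1
F2 | step 2 | 2-iodo-6,7-dimethoxy-4H-chromen-4-one | COc1cc2oc(I)cc(=O)c2cc1OC
F3 | step 1 | 2-hydroxy-6,7-dimethoxychroman-4-one (racemic) | COc1cc2c(cc1OC)C(=O)CC(O)O2
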